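Numbering: ring A is C1–C5 and C10 (C2 ketone, C4 ester-bearing quaternary carbon), ring B is C5–C10, the side chain C11–C15 hangs on C9. Ring A is closed by a carbonylative [5+1] annulation: CO becomes C2 and is stitched between C3 (a neopentyl iodide on C4) and C1 (terminus of an exocyclic C10=C1 methylene on ring B), giving the C1=C10 enone directly. The step exploits the quaternary C4 (no β-hydrogen, no direct cyclization) and the fully substituted C10. The precursor comes from (R)-carvone, whose isopropenyl stereocentre relays C8, C9, C5 and C4 (malonate Claisen rearrangement) and is then excised; C13 is bought.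

Key step: step 14

Remark: TBDPS = tert-butyldiphenylsilyl; 1, 6, 14 and Bu3SnCH2OH are taken to be commercial; the malonate stereocentre of 15 and 16 is irrelevant because step 11 planarizes it.

Step 1
Reactants: 1 (R)-3-methylglutaric acid monomethyl ester
Product: 2 methyl (3R)-5-hydroxy-3-methylpentanoate
Conditions: BH3·SMe2, THF, 0 °C to rt; MeOH quench
Reagents that add atoms: none
Why: Borane reduces the free carboxylic acid (via an acyloxyborane) far faster than the methyl ester, so only the acid terminus becomes the primary alcohol and the C13 stereocentre, bought with 1, is untouched (chemoselective borane reduction).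

Step 2
Reactants: 2 methyl (3R)-5-hydroxy-3-methylpentanoate
Product: 3 methyl (3S)-5-iodo-3-methylpentanoate
Conditions: I2, PPh3, imidazole, CH2Cl2, 0 °C to rt
Reagents that add atoms: iodine, II
Why: Appel-type iodination (Garegg–Samuelsson conditions) turns the primary alcohol into the iodide by SN2 displacement of the alkoxyphosphonium group and at the same time removes the risk of lactonisation.

Step 3
Reactants: 3 methyl (3S)-5-iodo-3-methylpentanoate
Product: 4 (3S)-5-iodo-3-methylpentan-1-ol
Conditions: i-Bu2AlH (2.2 equiv), CH2Cl2, −78 to 0 °C; aq. KNaC4H4O6 (potassium sodium tartrate) work-up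
Reagents that add atoms: none
Why: i-Bu2AlH reduces the ester to the primary alcohol while a primary alkyl iodide is inert to it at low temperature (ester reduction).

Step 4
Reactants: 4 (3S)-5-iodo-3-methylpentan-1-ol
Product: 5 tert-butyl{[(3S)-5-iodo-3-methylpentyl]oxy}diphenylsilane
Conditions: TBDPSCl, Et3N, DMAP (cat.), CH2Cl2, 0 °C to rt
Reagents that add atoms: tert-butyl(chloro)diphenylsilane, CC(C)(C)[Si](Cl)(c1ccccc1)c1ccccc1
Why: Silyl ether formation on the primary alcohol gives a bulky TBDPS group that should survive bases, palladium, ozone and radicals up to the last step.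

Step 5
Reactants: 6 (R)-(−)-carvone
Product: 8 trimethyl{[(3R,5R)-2,3-dimethyl-5-(prop-1-en-2-yl)cyclohex-1-en-1-yl]oxy}silane, via bromomagnesium enolate 7 (not isolated)
Conditions: MeMgBr, CuBr·SMe2 (5 mol %), THF, −40 °C; then Me3SiCl, Et3N, HMPA, −40 °C to rt
Reagents that add atoms: methylmagnesium bromide, C[Mg]Br; chlorotrimethylsilane, C[Si](C)(C)Cl
Why: Copper-catalysed conjugate addition of the Grignard reagent occurs axially and trans to the isopropenyl group of carvone (substrate control, sets C8), and HMPA-promoted O-silylation of the resulting bromomagnesium enolate stores it as a regiodefined silyl enol ether.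

Step 6
Reactants: 8 silyl enol ether; 5 TBDPS-protected iodide
Product: 10 (2S,3R,5R)-2-[(3R)-5-(TBDPS-oxy)-3-methylpentyl]-2,3-dimethyl-5-(prop-1-en-2-yl)cyclohexan-1-one, via lithium enolate 9 (not isolated)
Conditions: MeLi, THF, 0 °C; then 5, HMPA, −78 °C to rt
Reagents that add atoms: none
Why: MeLi cleaves the silyl enol ether to the tetrasubstituted lithium enolate, which is C-alkylated by the primary iodide in an SN2 reaction on the face anti to the adjacent C8 methyl group, so the new quaternary C9 carries its methyl cis to the C8 methyl (enolate alkylation).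

Step 7
Reactants: 10 alkylated ketone
Product: 12 (3R,5R,6S)-6-[(3R)-5-(TBDPS-oxy)-3-methylpentyl]-5,6-dimethyl-3-(prop-1-en-2-yl)cyclohex-1-en-1-yl trifluoromethanesulfonate, via potassium enolate 11 (not isolated)
Conditions: KN(SiMe3)2, THF, −78 °C; then PhNTf2, −78 to 0 °C
Reagents that add atoms: N-phenylbis(trifluoromethanesulfonimide), O=S(=O)(N(c1ccccc1)S(=O)(=O)C(F)(F)F)C(F)(F)F
Why: Only the CH2 group α to the ketone is enolisable (C9 is quaternary), so deprotonation and O-sulfonylation with PhNTf2 give the C10–C5 enol triflate regiospecifically.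

Step 8
Reactants: 12 enol triflate
Product: 13 [(3R,5R,6S)-6-[(3R)-5-(TBDPS-oxy)-3-methylpentyl]-5,6-dimethyl-3-(prop-1-en-2-yl)cyclohex-1-en-1-yl]methanol
Conditions: Bu3SnCH2OH, Pd(PPh3)4 (cat.), LiCl, 1,4-dioxane, 100 °C
Reagents that add atoms: (tributylstannyl)methanol, CCCC[Sn](CCCC)(CCCC)CO
Why: Stille cross-coupling of the enol triflate with the hydroxymethyl stannane (LiCl-assisted transmetalation) installs C1 as an allylic CH2OH and keeps the C10=C5 double bond in place.

Step 9
Reactants: 14 dimethyl methylmalonate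
Product: 15 3-methoxy-2-methyl-3-oxopropanoic acid (racemic)
Conditions: KOH (1.0 equiv), MeOH, 0 °C to rt; then aq. HCl
Reagents that add atoms: potassium hydroxide, [K+].[OH-]
Why: One equivalent of hydroxide saponifies one of the two equivalent ester groups and the resulting carboxylate resists a second attack (mono-saponification).

Step 10
Reactants: 13 allylic alcohol; 15 malonic half-ester
Product: 16 [(3R,5R,6S)-6-[(3R)-5-(TBDPS-oxy)-3-methylpentyl]-5,6-dimethyl-3-(prop-1-en-2-yl)cyclohex-1-en-1-yl]methyl methyl 2-methylpropanedioate (both malonate epimers)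
Conditions: DCC, DMAP (cat.), CH2Cl2, 0 °C to rt
Reagents that add atoms: none
Why: Steglich esterification couples the unhindered primary allylic alcohol with the malonic half-ester under neutral conditions.

Step 11
Reactants: 16 allyl methyl methylmalonate
Product: 20 (2R)-2-[(1S,3S,4R,6R)-3-[(3R)-5-(TBDPS-oxy)-3-methylpentyl]-3,4-dimethyl-2-methylidene-6-(prop-1-en-2-yl)cyclohexyl]-3-methoxy-2-methyl-3-oxopropanoic acid, via lithium malonate enolate 17 (not isolated), via silyl ketene acetal 18 (not isolated), via trimethylsilyl ester 19 (not isolated)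
Conditions: LiN(SiMe3)2, THF, −78 °C; Me3SiCl, −78 °C to rt; PhMe, 80–100 °C; then 1 M HCl, THF, 0 °C
Reagents that add atoms: none
Why: Malonate variant of the Ireland–Claisen rearrangement: O-silylation of the lithium-chelated U-shaped enolate fixes the ketene acetal geometry (methyl cis to the allylic oxygen, CO2Me cis to OSiMe3), and the chair-like [3,3] shift, which bonds C4 to C5 on the ring face anti to the neighbouring isopropenyl group, sets the quaternary C4 and the tertiary C5 stereocentres in one event and moves the double bond into the exocyclic C10=C1 position.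

Step 12
Reactants: 20 malonic half-acid
Product: 22 methyl (2R)-2-[(1S,3S,4R,6R)-3-[(3R)-5-(TBDPS-oxy)-3-methylpentyl]-3,4-dimethyl-2-methylidene-6-(prop-1-en-2-yl)cyclohexyl]-3-hydroxy-2-methylpropanoate, via mixed carbonic anhydride 21 (not isolated)
Conditions: ClCO2Et, Et3N, THF, −10 °C; then NaBH4, THF/H2O, 0 °C
Reagents that add atoms: none
Why: Activation as the mixed carbonic anhydride allows NaBH4 to reduce the carboxyl group to CH2OH (future C3) while the hindered methyl ester on the same quaternary carbon is left alone.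

Step 13
Reactants: 22 neopentyl-type alcohol
Product: 23 methyl (2S)-2-[(1S,3S,4R,6R)-3-[(3R)-5-(TBDPS-oxy)-3-methylpentyl]-3,4-dimethyl-2-methylidene-6-(prop-1-en-2-yl)cyclohexyl]-3-iodo-2-methylpropanoate
Conditions: I2, PPh3, imidazole, PhMe, 90 °C
Reagents that add atoms: iodine, II
Why: Appel-type iodination of the neopentyl-type alcohol needs heat but should proceed without rearrangement because the ester on the neighbouring quaternary carbon disfavours a cationic pathway.

Step 14
Reactants: 23 neopentyl iodide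
Product: 24 methyl (1S,5S,6R,8R,8aS)-5-[(3R)-5-(TBDPS-oxy)-3-methylpentyl]-1,5,6-trimethyl-3-oxo-8-(prop-1-en-2-yl)-1,2,3,5,6,7,8,8a-octahydronaphthalene-1-carboxylate
Conditions: Pd(PPh3)4 (10 mol %), CO (50 atm), i-Pr2NEt, PhH, 130 °C
Reagents that add atoms: carbon monoxide, [C-]#[O+]
Why: Zerovalent palladium abstracts the iodine atom of the neopentyl iodide (hybrid radical–organometallic Heck-type manifold); the C3 radical, which has no β-hydrogen and cannot cyclise directly (4-exo or 5-endo only), captures CO to give the C2 acyl species. The closest known reaction type is the palladium-catalysed carbonylative Heck-type cyclisation of unactivated alkyl iodides onto tethered alkenes to give cyclic enones, itself related to free-radical carbonylation–cyclisation. Ring A closes by 6-endo-trig attack of the acyl radical on C1, the unsubstituted terminus of the exocyclic C10=C1 alkene, which forms the C1–C2 bond and a tertiary radical at C10; palladium-mediated loss of a hydrogen from C1 then gives the conjugated C1=C10 enone. No new stereocentre is created: C4 and C5 pass through unchanged and C10 ends sp2. The step needs CO capture to outrun cyclisation onto the isopropenyl group, acyl attack at C1 rather than at C10 (5-exo) or at the isopropenyl terminus (7-endo) and hydrogen loss from C1 rather than from C5; the high CO pressure, the quaternary C4 (gem-dialkyl effect, no β-elimination), the fully substituted C10 (it disfavours 5-exo attack and gives a tertiary radical) and the conjugation gained with the C2 ketone should secure these.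

Step 15
Reactants: 24 isopropenyl enone
Product: 26 methyl (1S,5S,6R,8aS)-5-[(3R)-5-(TBDPS-oxy)-3-methylpentyl]-1,5,6-trimethyl-3-oxo-1,2,3,5,6,7,8,8a-octahydronaphthalene-1-carboxylate, via methoxy hydroperoxide 25 (not isolated)
Conditions: O3 (1 equiv), MeOH, −78 °C; then FeSO4·7H2O, PhSH, −78 °C to rt
Reagents that add atoms: none
Why: Ozone attacks the electron-rich 1,1-disubstituted isopropenyl alkene in preference to the conjugated, trisubstituted enone; the methoxy hydroperoxide is reduced by FeSO4 to an alkoxy radical that fragments by β-scission (loss of methyl acetate) and the C6 radical takes a hydrogen atom from thiophenol (ozonolysis followed by iron-mediated hydrodealkenylation), which removes the stereocentre that steered the route.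

Step 16
Reactants: 26 silyl ether
Product: 27 methyl (1S,5S,6R,8aS)-5-[(3R)-5-hydroxy-3-methylpentyl]-1,5,6-trimethyl-3-oxo-1,2,3,5,6,7,8,8a-octahydronaphthalene-1-carboxylate
Conditions: HF·pyridine, THF/pyridine, 0 °C to rt
Reagents that add atoms: none
Why: Fluoride cleaves the Si–O bond of the primary silyl ether (desilylation) under buffered, non-basic conditions that do not touch the enone, the methyl ester or the γ-stereocentre C5.

Compound list

1 | (3R)-5-methoxy-3-methyl-5-oxopentanoic acid | COC(=O)C[C@H](C)CC(=O)O | starting material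
2 | methyl (3R)-5-hydroxy-3-methylpentanoate | COC(=O)C[C@H](C)CCO | intermediate
3 | methyl (3S)-5-iodo-3-methylpentanoate | COC(=O)C[C@H](C)CCI | intermediate
4 | (3S)-5-iodo-3-methylpentan-1-ol | OCC[C@H](C)CCI | intermediate
5 | tert-butyl{[(3S)-5-iodo-3-methylpentyl]oxy}diphenylsilane | ICC[C@@H](C)CCO[Si](c1ccccc1)(c1ccccc1)C(C)(C)C | intermediate
6 | (R)-(−)-carvone, (5R)-2-methyl-5-(prop-1-en-2-yl)cyclohex-2-en-1-one | O=C1C[C@H](C(C)=C)CC=C1C | starting material
7 | bromomagnesium (3R,5R)-2,3-dimethyl-5-(prop-1-en-2-yl)cyclohex-1-en-1-olate | CC1=C([O-])C[C@H](C(C)=C)C[C@H]1C.[Mg+2].[Br-] | intermediate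
8 | trimethyl{[(3R,5R)-2,3-dimethyl-5-(prop-1-en-2-yl)cyclohex-1-en-1-yl]oxy}silane | CC1=C(O[Si](C)(C)C)C[C@H](C(C)=C)C[C@H]1C | intermediate
9 | lithium (3R,5R)-2,3-dimethyl-5-(prop-1-en-2-yl)cyclohex-1-en-1-olate | CC1=C([O-])C[C@H](C(C)=C)C[C@H]1C.[Li+] | intermediate
10 | (2S,3R,5R)-2-[(3R)-5-{[tert-butyl(diphenyl)silyl]oxy}-3-methylpentyl]-2,3-dimethyl-5-(prop-1-en-2-yl)cyclohexan-1-one | O=C1C[C@H](C(C)=C)C[C@@H](C)[C@]1(C)CC[C@@H](C)CCO[Si](c1ccccc1)(c1ccccc1)C(C)(C)C | intermediate
11 | potassium enolate of 10 (enolate towards the ring CH2; stereocentres as in 10) | [K+].[O-]C1=C[C@H](C(C)=C)C[C@@H](C)[C@]1(C)CC[C@@H](C)CCO[Si](c1ccccc1)(c1ccccc1)C(C)(C)C | intermediate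
12 | (3R,5R,6S)-6-[(3R)-5-{[tert-butyl(diphenyl)silyl]oxy}-3-methylpentyl]-5,6-dimethyl-3-(prop-1-en-2-yl)cyclohex-1-en-1-yl trifluoromethanesulfonate | O=S(=O)(OC1=C[C@H](C(C)=C)C[C@@H](C)[C@]1(C)CC[C@@H](C)CCO[Si](c2ccccc2)(c2ccccc2)C(C)(C)C)C(F)(F)F | intermediate
13 | [(3R,5R,6S)-6-[(3R)-5-{[tert-butyl(diphenyl)silyl]oxy}-3-methylpentyl]-5,6-dimethyl-3-(prop-1-en-2-yl)cyclohex-1-en-1-yl]methanol | OCC1=C[C@H](C(C)=C)C[C@@H](C)[C@]1(C)CC[C@@H](C)CCO[Si](c1ccccc1)(c1ccccc1)C(C)(C)C | intermediate
14 | dimethyl 2-methylpropanedioate | COC(=O)C(C)C(=O)OC | starting material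
15 | 3-methoxy-2-methyl-3-oxopropanoic acid (racemic) | COC(=O)C(C)C(=O)O | intermediate
16 | [(3R,5R,6S)-6-[(3R)-5-{[tert-butyl(diphenyl)silyl]oxy}-3-methylpentyl]-5,6-dimethyl-3-(prop-1-en-2-yl)cyclohex-1-en-1-yl]methyl methyl 2-methylpropanedioate (both epimers at the malonate carbon) | COC(=O)C(C)C(=O)OCC1=C[C@H](C(C)=C)C[C@@H](C)[C@]1(C)CC[C@@H](C)CCO[Si](c1ccccc1)(c1ccccc1)C(C)(C)C | intermediate
17 | lithium enolate of 16 (chelated U shape, O− cis to CO2Me) | [Li+].COC(=O)/C(C)=C(\[O-])OCC1=C[C@H](C(C)=C)C[C@@H](C)[C@]1(C)CC[C@@H](C)CCO[Si](c1ccccc1)(c1ccccc1)C(C)(C)C | intermediate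
18 | O-trimethylsilyl ketene acetal of 16 (OSiMe3 cis to CO2Me, methyl cis to the allylic oxygen) | COC(=O)/C(C)=C(\O[Si](C)(C)C)OCC1=C[C@H](C(C)=C)C[C@@H](C)[C@]1(C)CC[C@@H](C)CCO[Si](c1ccccc1)(c1ccccc1)C(C)(C)C | intermediate
19 | trimethylsilyl ester of acid 20 (stereocentres as in 20) | C=C1[C@@H]([C@@](C)(C(=O)OC)C(=O)O[Si](C)(C)C)[C@H](C(C)=C)C[C@@H](C)[C@]1(C)CC[C@@H](C)CCO[Si](c1ccccc1)(c1ccccc1)C(C)(C)C | intermediate
20 | (2R)-2-[(1S,3S,4R,6R)-3-[(3R)-5-{[tert-butyl(diphenyl)silyl]oxy}-3-methylpentyl]-3,4-dimethyl-2-methylidene-6-(prop-1-en-2-yl)cyclohexyl]-3-methoxy-2-methyl-3-oxopropanoic acid | C=C1[C@@H]([C@@](C)(C(=O)OC)C(=O)O)[C@H](C(C)=C)C[C@@H](C)[C@]1(C)CC[C@@H](C)CCO[Si](c1ccccc1)(c1ccccc1)C(C)(C)C | intermediate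
21 | ethyl carbonic mixed anhydride of acid 20 (stereocentres as in 20) | C=C1[C@@H]([C@@](C)(C(=O)OC)C(=O)OC(=O)OCC)[C@H](C(C)=C)C[C@@H](C)[C@]1(C)CC[C@@H](C)CCO[Si](c1ccccc1)(c1ccccc1)C(C)(C)C | intermediate
22 | methyl (2R)-2-[(1S,3S,4R,6R)-3-[(3R)-5-{[tert-butyl(diphenyl)silyl]oxy}-3-methylpentyl]-3,4-dimethyl-2-methylidene-6-(prop-1-en-2-yl)cyclohexyl]-3-hydroxy-2-methylpropanoate | C=C1[C@@H]([C@@](C)(C(=O)OC)CO)[C@H](C(C)=C)C[C@@H](C)[C@]1(C)CC[C@@H](C)CCO[Si](c1ccccc1)(c1ccccc1)C(C)(C)C | intermediate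
23 | methyl (2S)-2-[(1S,3S,4R,6R)-3-[(3R)-5-{[tert-butyl(diphenyl)silyl]oxy}-3-methylpentyl]-3,4-dimethyl-2-methylidene-6-(prop-1-en-2-yl)cyclohexyl]-3-iodo-2-methylpropanoate | C=C1[C@@H]([C@@](C)(C(=O)OC)CI)[C@H](C(C)=C)C[C@@H](C)[C@]1(C)CC[C@@H](C)CCO[Si](c1ccccc1)(c1ccccc1)C(C)(C)C | intermediate
24 | methyl (1S,5S,6R,8R,8aS)-5-[(3R)-5-{[tert-butyl(diphenyl)silyl]oxy}-3-methylpentyl]-1,5,6-trimethyl-3-oxo-8-(prop-1-en-2-yl)-1,2,3,5,6,7,8,8a-octahydronaphthalene-1-carboxylate | COC(=O)[C@@]1(C)CC(=O)C=C2[C@@H]1[C@H](C(C)=C)C[C@@H](C)[C@]2(C)CC[C@@H](C)CCO[Si](c1ccccc1)(c1ccccc1)C(C)(C)C | intermediate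
25 | 24 with the isopropenyl group replaced by a 1-hydroperoxy-1-methoxyethyl group (both epimers at that carbon) | COC(=O)[C@@]1(C)CC(=O)C=C2[C@@H]1[C@H](C(C)(OC)OO)C[C@@H](C)[C@]2(C)CC[C@@H](C)CCO[Si](c1ccccc1)(c1ccccc1)C(C)(C)C | intermediate
26 | methyl (1S,5S,6R,8aS)-5-[(3R)-5-{[tert-butyl(diphenyl)silyl]oxy}-3-methylpentyl]-1,5,6-trimethyl-3-oxo-1,2,3,5,6,7,8,8a-octahydronaphthalene-1-carboxylate | COC(=O)[C@@]1(C)CC(=O)C=C2[C@@H]1CC[C@@H](C)[C@]2(C)CC[C@@H](C)CCO[Si](c1ccccc1)(c1ccccc1)C(C)(C)C | intermediate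
27 | methyl (1S,5S,6R,8aS)-5-[(3R)-5-hydroxy-3-methylpentyl]-1,5,6-trimethyl-3-oxo-1,2,3,5,6,7,8,8a-octahydronaphthalene-1-carboxylate | COC(=O)[C@@]1(C)CC(=O)C=C2[C@@H]1CC[C@@H](C)[C@]2(C)CC[C@@H](C)CCO | target

Total step count: 16. Longest linear sequence: 14 steps (from 1 through steps 1–4, 6–8 and 10–16).

Steps most likely to fail

Step 14. The carbonylative cyclization may suffer from hydrogen-atom capture before CO uptake, from attack of the acyl intermediate on the isopropenyl terminus, from palladium-hydride migration of the isopropenyl double bond, or from hydrogen loss toward C5 with erosion of the C5 configuration. The fallback sets out from 23 and separates ring closure from unsaturation. Tin-free radical carbonylation (CO 80 atm, (Me3Si)3SiH, AIBN, PhH, 80 °C) should close ring A by the same 6-endo acyl radical attack on C1, giving the saturated ring A ketone F1 as a mixture of C10 epimers. Dehydrogenation of the saturated ring A ketone F1 with IBX (DMSO, 70 °C) can only run toward C1–C10, because C4 carries no hydrogen, and comes back to the route at 24.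

Step 11. The [3,3] shift of the ester-stabilized ketene acetal may be slow, forcing may bring decarboxylation of the malonic half-ester, and loss of ketene acetal geometry would scramble C4. The fallback sets out from 13. Acid-catalysed exchange with methyl 3,3-dimethoxy-2-methylpropanoate (EtCO2H cat., xylene, 140 °C, removal of MeOH) should give the (E)-β-alkoxyacrylate F2, in which alkene geometry places the methyl group cis to the allylic oxygen. In the same pot the (E)-β-alkoxyacrylate F2 should undergo the aliphatic Claisen rearrangement through the same chair to the α-formyl ester F3. Reduction of the α-formyl ester F3 with NaBH4 (MeOH, 0 °C) comes back to the route at 22.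

Step 6. SN2 attack of the hindered tetrasubstituted enolate on an unactivated primary iodide may be too slow, so that proton transfer, O-alkylation or elimination of the iodide take over. The fallback sets out from 5 and 8 and makes the C9–C11 bond by a Lewis-acid aldol addition instead. Kornblum oxidation of 5 (DMSO, NaHCO3, 110 °C) gives the aldehyde F4. Mukaiyama aldol addition of 8 to the aldehyde F4 (TiCl4, CH2Cl2, −78 °C) should give the β-hydroxy ketone F5 with the same facial preference anti to the C8 methyl. Acylation with PhOC(S)Cl (pyridine, DMAP) gives the phenyl thionocarbonate F6, and Barton–McCombie deoxygenation of the phenyl thionocarbonate F6 (Bu3SnH, AIBN, PhMe, 90 °C) comes back to the route at 10.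

Further compounds

F1 | step 14 | saturated ring A ketone: 24 with a C1–C10 single bond (both C10 epimers) | COC(=O)[C@@]1(C)CC(=O)CC2[C@@H]1[C@H](C(C)=C)C[C@@H](C)[C@]2(C)CC[C@@H](C)CCO[Si](c1ccccc1)(c1ccccc1)C(C)(C)C
F2 | step 11 | methyl (2E)-2-methyl-3-{[(3R,5R,6S)-6-[(3R)-5-{[tert-butyl(diphenyl)silyl]oxy}-3-methylpentyl]-5,6-dimethyl-3-(prop-1-en-2-yl)cyclohex-1-en-1-yl]methoxy}prop-2-enoate | COC(=O)/C(C)=C/OCC1=C[C@H](C(C)=C)C[C@@H](C)[C@]1(C)CC[C@@H](C)CCO[Si](c1ccccc1)(c1ccccc1)C(C)(C)C
F3 | step 11 | methyl (2R)-2-[(1S,3S,4R,6R)-3-[(3R)-5-{[tert-butyl(diphenyl)silyl]oxy}-3-methylpentyl]-3,4-dimethyl-2-methylidene-6-(prop-1-en-2-yl)cyclohexyl]-2-methyl-3-oxopropanoate | C=C1[C@@H]([C@@](C)(C(=O)OC)C=O)[C@H](C(C)=C)C[C@@H](C)[C@]1(C)CC[C@@H](C)CCO[Si](c1ccccc1)(c1ccccc1)C(C)(C)C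
F4 | step 6 | (3S)-5-{[tert-butyl(diphenyl)silyl]oxy}-3-methylpentanal | O=CC[C@@H](C)CCO[Si](c1ccccc1)(c1ccccc1)C(C)(C)C
F5 | step 6 | aldol adduct: 10 with a hydroxyl group on the side-chain carbon attached to the ring (both carbinol epimers) | O=C1C[C@H](C(C)=C)C[C@@H](C)[C@]1(C)C(O)C[C@@H](C)CCO[Si](c1ccccc1)(c1ccccc1)C(C)(C)C
F6 | step 6 | O-phenyl thionocarbonate of F5 | O=C1C[C@H](C(C)=C)C[C@@H](C)[C@]1(C)C(OC(=S)Oc1ccccc1)C[C@@H](C)CCO[Si](c1ccccc1)(c1ccccc1)C(C)(C)C
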